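**Assumption:** the SMILES specifies a trans (E) alkene and an (R) benzylic carbinol. I derived (R) from the neighbour order at the stereocentre. The E/Z mixture from RCM is assumed to be separable.

## Retrosynthetic overview
- Target ← demethylation of a trimethyl ether ← asymmetric transfer hydrogenation (ATH) of the macrocyclic aryl ketone, which sets the (R)-carbinol last.
- The 22-membered ring, including the E-alkene, is closed by RCM of a diaryl ether that carries two terminal alkene chains.
- That diene comes from a late Ullmann C–O coupling of an aryl iodide (the 3-methoxy-5-heptenylphenyl half) with a 2,6-dimethoxyphenol (the 4-nonenoyl half).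
- Both halves are built from small pieces: 1,3-dibromobenzene with 1,6-heptadiene, and resorcinol with 1,7-octadiene. The diene chains are attached by B-alkyl Suzuki and carbonylative Suzuki couplings.

## Route

**Step 1**
Reactants: 1 (1,3-dibromobenzene, Brc1cccc(Br)c1)
Product: 2 (3,5-dibromophenol)
Conditions: (a) HBpin, [Ir(OMe)(cod)]2, dtbpy, THF, 80 °C; (b) Oxone, acetone/H2O, rt (one pot)
Reagents that add atoms: HBpin (CC1(C)OBOC1(C)C); Oxone (KHSO5, OOS(=O)(=O)[O-].[K+]), which supplies the phenol O
Why: Ir-catalysed C–H borylation is sterically controlled, so it goes to C5, the only position not flanked by a substituent. Oxidative B→OH conversion then gives the phenol (no stereocentre).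

**Step 2**
Reactants: 2
Product: 3 (3,5-dibromoanisole)
Conditions: MeI, K2CO3, acetone, reflux
Reagents that add atoms: MeI (CI)
Why: Simple Williamson O-methylation of the phenol.

**Step 3**
Reactants: 4 (1,6-heptadiene, C=CCCCC=C)
Product: 5 (B-(hept-6-en-1-yl)-9-BBN)
Conditions: 9-BBN dimer (1 equiv BH), THF, 0 °C→rt; excess diene (3 equiv) and solvent removed in vacuo
Reagents that add atoms: 9-BBN (C1CC2CCCC(C1)B2)
Why: 9-BBN hydroborates a terminal alkene anti-Markovnikov, and the excess diene limits bis-hydroboration, leaving one alkene free for the later RCM.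

**Step 4**
Reactants: 3 (2.5 equiv), 5
Product: 6 (1-bromo-3-(hept-6-en-1-yl)-5-methoxybenzene)
Conditions: PdCl2(dppf) (5 mol%), aq. K3PO4, THF, 60 °C
Reagents that add atoms: none
Why: B-alkyl Suzuki–Miyaura coupling; excess dibromide favours mono-coupling (the recovered dibromide is recycled).

**Step 5**
Reactants: 6
Product: 7 (1-(hept-6-en-1-yl)-3-iodo-5-methoxybenzene, fragment A)
Conditions: NaI (2 equiv), CuI (5 mol%), trans-N,N'-dimethylcyclohexane-1,2-diamine (10 mol%), dioxane, 110 °C
Reagents that add atoms: NaI ([Na+].[I-])
Why: Cu-catalysed aromatic Finkelstein reaction gives the more reactive iodide for the hindered Ullmann coupling, and NaBr precipitation drives it.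

**Step 6**
Reactants: 8 (resorcinol, Oc1cccc(O)c1)
Product: 9 (1,3-dimethoxybenzene)
Conditions: MeI (2.5 equiv), K2CO3, acetone, reflux
Reagents that add atoms: MeI (CI)
Why: Double O-methylation.

**Step 7**
Reactants: 9
Product: 10 (2,6-dimethoxyphenol)
Conditions: (a) n-BuLi, THF, 0 °C→rt; (b) B(OMe)3, −78 °C→rt; (c) H2O2, aq. NaOH, 0 °C
Reagents that add atoms: H2O2 (OO), which supplies the phenol O; B(OMe)3 (COB(OC)OC) is lost as borate
Why: Directed ortho-metalation occurs at C2 between the two OMe groups, and boronate oxidation then installs the central oxygen.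

**Step 8**
Reactants: 10
Product: 11 (4-iodo-2,6-dimethoxyphenol)
Conditions: NIS, MeCN, 0 °C→rt, dark
Reagents that add atoms: NIS (O=C1CCC(=O)N1I)
Why: Electrophilic iodination of the phenol goes para because both ortho positions are blocked.

**Step 9**
Reactants: 12 (1,7-octadiene, C=CCCCCC=C)
Product: 13 (B-(oct-7-en-1-yl)-9-BBN)
Conditions: 9-BBN dimer (1 equiv BH), THF, 0 °C→rt; excess diene (3 equiv) removed in vacuo
Reagents that add atoms: 9-BBN (C1CC2CCCC(C1)B2)
Why: Mono-hydroboration of the symmetric diene, as in Step 3.

**Step 10**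
Reactants: 11, 13
Product: 14 (1-(4-hydroxy-3,5-dimethoxyphenyl)non-8-en-1-one, fragment B)
Conditions: PdCl2(dppf) (5 mol%), K3PO4, CO (1 atm), dioxane, 80 °C
Reagents that add atoms: CO ([C-]#[O+])
Why: Carbonylative B-alkyl Suzuki coupling inserts CO between the aryl iodide and the alkyl group to give the aryl alkyl ketone; the phenol is tolerated as its phenoxide.

**Step 11 (fragment coupling)**
Reactants: 7 (1.2 equiv), 14
Product: 15 (diaryl ether diene, COc1cc(CCCCCC=C)cc(Oc2c(OC)cc(cc2OC)C(=O)CCCCCCC=C)c1)
Conditions: CuI (10 mol%), picolinic acid (20 mol%), K3PO4, DMSO, 90–100 °C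
Reagents that add atoms: none
Why: Cu/picolinic acid Ullmann-type C–O coupling is the method suited to di-ortho-substituted phenols. It joins the two similarly sized halves, and the ketone and terminal alkenes are inert under these conditions.

**Step 12**
Reactants: 15
Product: 16 (22-membered macrocyclic E-enone, COc1cc2cc(c1)Oc1c(OC)cc(cc1OC)C(=O)CCCCCC/C=C/CCCCC2)
Conditions: Grubbs II (5–10 mol%), 1,4-benzoquinone (10 mol%), CH2Cl2 (2 mM), 40 °C, N2 sparge; E isomer isolated by AgNO3-silica chromatography
Reagents that add atoms: none
Why: Ring-closing metathesis under high dilution closes the macrocycle with loss of ethylene, and large rings favour the thermodynamic E-alkene.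

**Step 13**
Reactants: 16
Product: 17 ((R)-alcohol trimethyl ether, COc1cc2cc(c1)Oc1c(OC)cc(cc1OC)[C@H](O)CCCCCC/C=C/CCCCC2)
Conditions: RuCl[(R,R)-TsDPEN](p-cymene) (3 mol%), HCO2H/Et3N (5:2), CH2Cl2, 35 °C
Reagents that add atoms: none (formate supplies only H)
Why: Noyori asymmetric transfer hydrogenation of an aryl alkyl ketone with the (R,R) catalyst gives the (R)-carbinol, the same sense as (R)-1-phenylethanol from acetophenone. The isolated E-alkene is untouched.

**Step 14**
Reactants: 17
Product: 18 (target)
Conditions: NaSEt (10 equiv), DMF, 130 °C, then aq. HCl quench under N2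
Reagents that add atoms: none (the methyl groups leave as EtSMe)
Why: SN2 thiolate demethylation of all three aryl methyl ethers leaves the non-ionisable benzylic alcohol, the E-alkene and the stereocentre intact.

## Compound list
1 | 1,3-dibromobenzene | Brc1cccc(Br)c1 | starting material
2 | 3,5-dibromophenol | Oc1cc(Br)cc(Br)c1 | intermediate
3 | 3,5-dibromoanisole | COc1cc(Br)cc(Br)c1 | intermediate
4 | 1,6-heptadiene | C=CCCCC=C | starting material
5 | B-(hept-6-en-1-yl)-9-BBN | C=CCCCCCB1C2CCCC1CCC2 | intermediate
6 | 1-bromo-3-(hept-6-en-1-yl)-5-methoxybenzene | COc1cc(Br)cc(CCCCCC=C)c1 | intermediate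
7 | 1-(hept-6-en-1-yl)-3-iodo-5-methoxybenzene | COc1cc(I)cc(CCCCCC=C)c1 | intermediate (fragment A)
8 | resorcinol | Oc1cccc(O)c1 | starting material
9 | 1,3-dimethoxybenzene | COc1cccc(OC)c1 | intermediate
10 | 2,6-dimethoxyphenol | COc1cccc(OC)c1O | intermediate
11 | 4-iodo-2,6-dimethoxyphenol | COc1cc(I)cc(OC)c1O | intermediate
12 | 1,7-octadiene | C=CCCCCC=C | starting material
13 | B-(oct-7-en-1-yl)-9-BBN | C=CCCCCCCB1C2CCCC1CCC2 | intermediate
14 | 1-(4-hydroxy-3,5-dimethoxyphenyl)non-8-en-1-one | C=CCCCCCCC(=O)c1cc(OC)c(O)c(OC)c1 | intermediate (fragment B)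
15 | diaryl ether diene | COc1cc(CCCCCC=C)cc(Oc2c(OC)cc(cc2OC)C(=O)CCCCCCC=C)c1 | intermediate
16 | macrocyclic E-enone trimethyl ether | COc1cc2cc(c1)Oc1c(OC)cc(cc1OC)C(=O)CCCCCC/C=C/CCCCC2 | intermediate
17 | (R)-macrocyclic alcohol trimethyl ether | COc1cc2cc(c1)Oc1c(OC)cc(cc1OC)[C@H](O)CCCCCC/C=C/CCCCC2 | intermediate
18 | target | Oc1cc2cc(c1)Oc1c(O)cc(cc1O)[C@H](O)CCCCCC/C=C/CCCCC2 | target

## Step count
Total steps: 14. Longest linear sequence: 8 (resorcinol → 9 → 10 → 11 → 14 → 15 → 16 → 17 → 18, i.e. Steps 6, 7, 8, 10, 11, 12, 13, 14), which is 57% of the total.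

## Three steps most likely to fail
1. **Step 11 (Ullmann coupling):** the di-ortho-methoxy phenol is hindered and made less nucleophilic by the para acyl group. Fallback: switch to metal-free or Cu-catalysed arylation of the phenol with a diaryliodonium salt derived from the ring-A arene, or carry out the coupling on the reduced alcohol (protected as a silyl ether) instead of the ketone.
2. **Step 12 (RCM):** a 22-membered ring can give a poor E/Z ratio, oligomers or alkene isomerisation. Fallback: use ring-closing alkyne metathesis on the corresponding diyne, then trans-hydrosilylation and protodesilylation to set the E-alkene. Alternatively, close the ring by an intramolecular Julia–Kocienski olefination.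
3. **Step 14 (exhaustive demethylation):** the harsh thiolate conditions may give incomplete or over-reaction. Fallback: rebuild fragments 7 and 14 with MOM-protected phenols, using lithiation of 1,3-bis(MOM-oxy)benzene in place of Steps 6–7, and remove the MOM groups under mild acid (ZnBr2/n-PrSH) in the last step.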